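Early times opened the meeting. The chair reported that Tuesday's run had 29.1% of its electrophile as product by 4.00 h and 37.0% by 12.0 h. After that it crept, to 42.5% at 48.0 h. The meeting called the reading at 12.0 h the knee.

common to all: electrophile 0.30 M

| run | nucleophile | remark | time |
|---|---|---|---|
| Tuesday's | 0.22 M | run made earlier |  |
| dawn | 0.330 M |  | 50 h |
| spring | 0.490 M |  | 50 h |

- Tuesday's (time / h: electrophile / %, product / %): 4.00: 71.1, 29.1; 6.00: 67.6, 32.7; 12.0: 64.2, 37.0; 20.0: 61.2, 38.8; 30.0: 60.3, 39.9; 48.0: 58.0, 42.5

(standard deviation of a reading: 0.5 percentage points)

- the analysis behind the earlier runs scatters by 0.5 percentage points, standard deviation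

- part of the electrophile that has reacted at the end, dawn
- part of the electrophile that has reacted at the end, spring
- what raising the concentration of nucleophile from its lowest to its highest value here does to the part of the electrophile that has reacted (changes below 5 percentage points count as none) (no change / it falls / it rises)

The analyst divided the nucleophile charge by the electrophile reacted at the knee. She called this the nucleophile cost, the nucleophile charged per electrophile reacted up to the knee, and read it as 1.98, a reading with the scatter of the analysis.

She argued that the knee fraction of a flask is its nucleophile charge over the cost times its electrophile charge. That gave 55.5% for dawn and 82.4% for spring. She noted that 50 h lies past Tuesday's knee, so she added Tuesday's creep of 5.5 percentage points. Her reckoning was 61.0% for dawn and 87.9% for spring. The gap of 27 points exceeds 5 points, so she expected a rise.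

The forecast was then read out: 56% for dawn, 69% for spring, and it rises. Its ground was “The two pictures agree, so conversion rises”. The chair minuted that the analyst's numbers stood above it in dawn and in spring.

The flasks gave 60.2% in dawn and 83.8% in spring, so it rises, by 24 points.

    electrophile + nucleophile → acid set free + product (k = 3.10 × 10⁻⁴ M⁻¹ s⁻¹)
    nucleophile + acid set free ⇌ protonated nucleophile, settled at all times (K = 1900 M⁻¹)
    nucleophile ⇌ dormant form (K = 0.510, k = 3.70 × 10⁻⁵ s⁻¹)

Spring ended above its reckoned knee of 82.4%, at 83.8%, with 1.14% of its nucleophile free, so nucleophile was the limiting reagent. The gap between spring and dawn comes from their difference in nucleophile charge. One part of that gap is the tying up of nucleophile with acid set free as protonated nucleophile: in the run with it taken away, the gap is 4.4 points instead of 24 points. The cost gives the neighbour flask, spring with 1.2 M of electrophile, a reckoned knee at 20.6%, and that flask stands at 26.1%.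

(The runs are calculated for an exercise, noise included.)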